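**Plan**
- Retrosynthesis (chromanone numbering): cut O1–C8a first, which turns the benzo ring into a 2-acyl-1,4-benzoquinone carrying a free side-chain alcohol; then C4–C4a (aryl ketone from a Weinreb amide and an aryllithium); then C2–C3 (palmitoyl chloride plus the CH2 of Meldrum's acid).
- Forward: the C18 chain is built first, joined to ortho-lithiated 1,4-bis(methoxymethoxy)benzene, unmasked to the acylhydroquinone triol and dehydrogenated to the quinone; the pyranone ring, the only ring formed, closes last.
- Enabling feature: the C5 and C8 hydroxyls sit para on the benzo ring (C4a, C5, C6, C7, C8, C8a), so this ring is a hydroquinone. In its quinone form C8a is β to both the C5 carbonyl and the C4 ketone, so the C2 hydroxyl can add there and tautomerisation returns both phenols.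
- Stereochemistry: the single stereocentre (C2, R) is set by RuCl2[(R)-BINAP] hydrogenation of the β-keto ester and carried through unchanged, since its C–O bond is never broken.

Key step: step 9

Step 1
Reactants: 1 palmitoyl chloride; 2 Meldrum's acid
Product: 4 methyl 3-oxooctadecanoate, via acyl Meldrum's acid 3 (not isolated)
Conditions: pyridine (2 equiv), CH2Cl2, 0 °C to rt; dilute HCl wash, concentrate; then MeOH, reflux
Reagents that add atoms: methanol, CO
Why: C5 acylation of Meldrum's acid followed by methanolysis through the acylketene with loss of acetone and CO2 (Oikawa–Yonemitsu β-keto ester synthesis) is routine for long-chain acid chlorides.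

Step 2
Reactants: 4 methyl 3-oxooctadecanoate
Product: 5 methyl (R)-3-hydroxyoctadecanoate
Conditions: RuCl2[(R)-BINAP] (0.2 mol %), H2 (50 atm), MeOH, 50 °C
Reagents that add atoms: none
Why: Noyori asymmetric hydrogenation of a β-keto ester, in which the ester carbonyl chelates ruthenium and the (R)-BINAP ligand delivers hydride to the ketone face that gives the (R)-carbinol, as it does for simple 3-oxoalkanoates.

Step 3
Reactants: 5 methyl (R)-3-hydroxyoctadecanoate
Product: 6 methyl (R)-3-[(tert-butyldimethylsilyl)oxy]octadecanoate
Conditions: TBSCl, imidazole, DMF/CH2Cl2, rt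
Reagents that add atoms: tert-butyldimethylsilyl chloride (TBSCl), CC(C)(C)[Si](C)(C)Cl
Why: Standard imidazole-promoted silylation of a secondary alcohol, which masks the hydroxyl against the organometallic reagents of steps 4 and 6.

Step 4
Reactants: 6 methyl (R)-3-[(tert-butyldimethylsilyl)oxy]octadecanoate
Product: 7 (R)-3-[(tert-butyldimethylsilyl)oxy]-N-methoxy-N-methyloctadecanamide
Conditions: MeNH(OMe)·HCl, iPrMgCl, THF, −20 to 0 °C
Reagents that add atoms: N,O-dimethylhydroxylamine hydrochloride, CNOC.Cl
Why: Direct ester-to-Weinreb-amide conversion by the magnesium amide of N,O-dimethylhydroxylamine (Weinreb amidation) is well established for β-silyloxy esters, and the low temperature should keep the silyloxy group from eliminating.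

Step 5
Reactants: 8 hydroquinone
Product: 9 1,4-bis(methoxymethoxy)benzene
Conditions: NaH (2.2 equiv), MOMCl (2.2 equiv), DMF, 0 °C to rt
Reagents that add atoms: chloromethyl methyl ether (MOMCl), COCCl
Why: Williamson-type O-alkylation of the bis-phenoxide gives the bis-MOM ether, whose acetal oxygens direct ortho-lithiation and which is cleaved by the same acid as the silyl ether.

Step 6
Reactants: 9 1,4-bis(methoxymethoxy)benzene; 7 (R)-3-[(tert-butyldimethylsilyl)oxy]-N-methoxy-N-methyloctadecanamide
Product: 11 (R)-1-[2,5-bis(methoxymethoxy)phenyl]-3-[(tert-butyldimethylsilyl)oxy]octadecan-1-one, via aryllithium 10 (not isolated)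
Conditions: 9 (1.6 equiv), n-BuLi (1.5 equiv), TMEDA, THF, 0 °C, 1 h; then 7 (1.0 equiv), −78 to 0 °C; aq. NH4Cl
Reagents that add atoms: none
Why: Directed ortho-metalation by the MOM ether gives the aryllithium, which should add once to the Weinreb amide (Weinreb ketone synthesis) because the chelated tetrahedral intermediate persists until the quench; the stereocentre is not involved.

Step 7
Reactants: 11 (R)-1-[2,5-bis(methoxymethoxy)phenyl]-3-[(tert-butyldimethylsilyl)oxy]octadecan-1-one
Product: 12 (R)-1-(2,5-dihydroxyphenyl)-3-hydroxyoctadecan-1-one
Conditions: HCl (1.25 M in MeOH), THF, rt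
Reagents that add atoms: none
Why: Acid-catalysed methanolysis cleaves the two aryl MOM acetals and the secondary silyl ether in one operation (standard acetal and silyl ether solvolysis), and dilute acid at room temperature should leave the β-hydroxy ketone undehydrated.

Step 8
Reactants: 12 (R)-1-(2,5-dihydroxyphenyl)-3-hydroxyoctadecan-1-one
Product: 13 (R)-2-(3-hydroxyoctadecanoyl)-1,4-benzoquinone
Conditions: Ag2O (3 equiv), MgSO4, dry CH2Cl2, rt, dark, 20 min; filter through Celite; filtrate used the same day
Reagents that add atoms: none
Why: Dehydrogenation of an acylhydroquinone by Ag2O over a drying agent is the classical preparation of 2-acyl-1,4-benzoquinones; the secondary alcohol is inert to Ag2O and the neutral aprotic medium offers no acid to trigger ring closure.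

Step 9
Reactants: 13 (R)-2-(3-hydroxyoctadecanoyl)-1,4-benzoquinone
Product: 14 (R)-5,8-dihydroxy-2-pentadecylchroman-4-one
Conditions: CSA (10 mol %), dry CH2Cl2 (0.005 M), 0 °C to rt, argon, dark; aq. Na2S2O4 wash on work-up
Reagents that add atoms: none
Why: Proposed new method: the side-chain hydroxyl adds in conjugate fashion to quinone C3 (the later C8a), the one ring carbon β to both the C1 ring carbonyl and the side-chain ketone, and the resulting 1,3-dicarbonyl enol aromatises by enolisation of the C4 carbonyl through loss of the C3 proton, so the step is a reagent-free isomerisation that forms O1–C8a and delivers the 5,8-diol directly. The closest known reaction type is the 1,4-addition of amines, thiols, hydrogen halides and alcohols at C3 of 2-acyl-1,4-benzoquinones with re-aromatisation to 3-substituted acylhydroquinones, here run intramolecularly with an alcohol. The pyranone ring closes 6-endo-trig, the attacked C2=C3 bond lying inside the new ring, and the acid-bridged syn arrangement of side-chain ketone and C1 carbonyl both activates C3 and turns the hydroxyl-bearing arm towards it. No stereocentre is created, and C2 of the chromanone stays R because its C–O bond is never broken and the mild acid should not open the ring by retro-oxa-Michael reaction. The selectivity needed is C3 over C5, C6 and the C1 carbonyl: C5 and C6 are singly activated and beyond the reach of the tether, and 1,2-addition at C1 gives only a reversible hemiketal whereas addition at C3 is made irreversible by aromatisation. High dilution favours the unimolecular closure over bimolecular redox exchange between product and unreacted quinone, the dithionite wash returns any over-oxidised product to 14, and hydroquinone 12 formed by that exchange can be passed through step 8 again.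

**Compound list**
1 | palmitoyl chloride (hexadecanoyl chloride) | CCCCCCCCCCCCCCCC(=O)Cl | starting material
2 | Meldrum's acid (2,2-dimethyl-1,3-dioxane-4,6-dione) | CC1(C)OC(=O)CC(=O)O1 | starting material
3 | 5-(1-hydroxyhexadecylidene)-2,2-dimethyl-1,3-dioxane-4,6-dione (acyl Meldrum's acid, enol form) | CCCCCCCCCCCCCCCC(O)=C1C(=O)OC(C)(C)OC1=O | intermediate (not isolated)
4 | methyl 3-oxooctadecanoate | CCCCCCCCCCCCCCCC(=O)CC(=O)OC | intermediate
5 | methyl (R)-3-hydroxyoctadecanoate | CCCCCCCCCCCCCCC[C@@H](O)CC(=O)OC | intermediate
6 | methyl (R)-3-[(tert-butyldimethylsilyl)oxy]octadecanoate | CCCCCCCCCCCCCCC[C@@H](O[Si](C)(C)C(C)(C)C)CC(=O)OC | intermediate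
7 | (R)-3-[(tert-butyldimethylsilyl)oxy]-N-methoxy-N-methyloctadecanamide | CCCCCCCCCCCCCCC[C@@H](O[Si](C)(C)C(C)(C)C)CC(=O)N(C)OC | intermediate
8 | hydroquinone (benzene-1,4-diol) | Oc1ccc(O)cc1 | starting material
9 | 1,4-bis(methoxymethoxy)benzene | COCOc1ccc(OCOC)cc1 | intermediate
10 | [2,5-bis(methoxymethoxy)phenyl]lithium | [Li]c1cc(OCOC)ccc1OCOC | intermediate (not isolated)
11 | (R)-1-[2,5-bis(methoxymethoxy)phenyl]-3-[(tert-butyldimethylsilyl)oxy]octadecan-1-one | CCCCCCCCCCCCCCC[C@@H](O[Si](C)(C)C(C)(C)C)CC(=O)c1cc(OCOC)ccc1OCOC | intermediate
12 | (R)-1-(2,5-dihydroxyphenyl)-3-hydroxyoctadecan-1-one | CCCCCCCCCCCCCCC[C@@H](O)CC(=O)c1cc(O)ccc1O | intermediate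
13 | (R)-2-(3-hydroxyoctadecanoyl)-1,4-benzoquinone | CCCCCCCCCCCCCCC[C@@H](O)CC(=O)C1=CC(=O)C=CC1=O | intermediate
14 | (R)-5,8-dihydroxy-2-pentadecylchroman-4-one | CCCCCCCCCCCCCCC[C@@H]1CC(=O)c2c(O)ccc(O)c2O1 | target

**Step count**
Total: 9 steps. Longest linear sequence: 8 steps (1, 2, 3, 4, 6, 7, 8, 9 from palmitoyl chloride); step 5 is a one-step branch that joins at step 6.

**Steps most likely to fail**

Step 9 (the unprecedented ring closure). The neutral alcohol may add too slowly, so that redox exchange between cyclised product and unreacted quinone outruns ring closure and strands material as hydroquinone 12, which cannot cyclise. The fallback uses known reaction types and sets out from 13. Dry HCl in Et2O at 0 °C should add chloride at the same doubly activated carbon (hydrohalogenation of a quinone) to give (R)-1-(2-chloro-3,6-dihydroxyphenyl)-3-hydroxyoctadecan-1-one F1. Ag2O over MgSO4 would return this to the quinone level as (R)-2-chloro-3-(3-hydroxyoctadecanoyl)-1,4-benzoquinone F2. Powdered K2CO3 in MeCN at 0 °C should then let the side-chain alkoxide displace chloride by addition–elimination, a closure that no redox exchange can undo, giving (R)-2-pentadecylchromane-4,5,8-trione F3. Aqueous Na2S2O4 reduces F3 to the hydroquinone, and the fallback rejoins the route at 14.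

Step 8. Ring closure may already start on the basic oxide surface, followed by over-oxidation of the cyclised hydroquinone, or the free-hydroxy acylquinone may decay during filtration and handling. The fallback sets out from 11 and also bypasses step 7. (NH4)2Ce(NO3)6 in MeCN/H2O at 0 °C should cleave the two MOM ethers oxidatively, leaving the silyl ether in place, to give the stable (R)-2-{3-[(tert-butyldimethylsilyl)oxy]octadecanoyl}-1,4-benzoquinone F4. Aqueous HF in MeCN at 0 °C then removes the silyl group, so the alcohol is set free only on the preformed quinone. The fallback comes back at 13, which forms in the flask and should close to 14 under the same acid; the work-up is as in step 9.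

Step 6. The hindered aryllithium may deprotonate the Weinreb amide at the α-carbon and the silyloxy group may β-eliminate, both in competition with carbonyl addition. The fallback sets out from 7. i-Bu2AlH in THF at −78 °C should reduce it to (R)-3-[(tert-butyldimethylsilyl)oxy]octadecanal F5. Aryllithium 10, made from 9 as before, should add to the more electrophilic aldehyde at −78 °C to give (3R)-1-[2,5-bis(methoxymethoxy)phenyl]-3-[(tert-butyldimethylsilyl)oxy]octadecan-1-ol F6 as a mixture of C1 epimers. Dess–Martin periodinane (NaHCO3, CH2Cl2) oxidises both epimers to the same ketone, and the fallback rejoins the route at 11.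

**Further compounds**
F1 | step 9 | (R)-1-(2-chloro-3,6-dihydroxyphenyl)-3-hydroxyoctadecan-1-one | CCCCCCCCCCCCCCC[C@@H](O)CC(=O)c1c(O)ccc(O)c1Cl
F2 | step 9 | (R)-2-chloro-3-(3-hydroxyoctadecanoyl)-1,4-benzoquinone | CCCCCCCCCCCCCCC[C@@H](O)CC(=O)C1=C(Cl)C(=O)C=CC1=O
F3 | step 9 | (R)-2-pentadecylchromane-4,5,8-trione | CCCCCCCCCCCCCCC[C@@H]1CC(=O)C2=C(O1)C(=O)C=CC2=O
F4 | step 8 | (R)-2-{3-[(tert-butyldimethylsilyl)oxy]octadecanoyl}-1,4-benzoquinone | CCCCCCCCCCCCCCC[C@@H](O[Si](C)(C)C(C)(C)C)CC(=O)C1=CC(=O)C=CC1=O
F5 | step 6 | (R)-3-[(tert-butyldimethylsilyl)oxy]octadecanal | CCCCCCCCCCCCCCC[C@@H](O[Si](C)(C)C(C)(C)C)CC=O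
F6 | step 6 | (3R)-1-[2,5-bis(methoxymethoxy)phenyl]-3-[(tert-butyldimethylsilyl)oxy]octadecan-1-ol (both C1 epimers) | CCCCCCCCCCCCCCC[C@@H](O[Si](C)(C)C(C)(C)C)CC(O)c1cc(OCOC)ccc1OCOC
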